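Remark on the chemistry: locants are skeleton locants (decalin C1–C10; ring A = C1–C5 and C10; ring B = C5–C10; C11 = benzylic carbon) and stereodescriptors refer to them; Ar = 5-methoxy-2-(methoxymethoxy)-3-methylphenyl; "octalin" and "decalin" mean the octahydro- and decahydronaphthalene skeleton; compounds 1, 4, 6, 8 and 18 are assumed purchasable.

## Structural features

The target is a cis-fused decalin: ring A (C1–C5, C10) carries an exocyclic isopropylidene at C3 and a 2-carboxyethyl chain at C4, and ring B (C5–C10) carries a methyl at C8 and, at C9, a methyl plus the benzylic carbon C11 that links to a 2-hydroxy-5-methoxy-3-methylphenyl ring. The five stereocentres form one unbroken chain C4–C5–C10–C9–C8 (4S,5R,8R,9S,10S), and two of them (C5, C9) are quaternary and separated only by the fusion methine C10. The C4 chain, the C5 methyl, H10, the C9 methyl and the C8 methyl all lie on one face of the bicycle and C11 on the other. Fragile elements are the tetrasubstituted olefin sitting γ,δ to a carboxylic acid (protic acid invites migration or lactonisation), the para-methoxyphenol (oxidation to the quinone) and, in any C3-carbonyl precursor, the α-centre C4 and the γ-centre C10 (both can epimerise). The real difficulty is the congested C8–C9–C10–C5 array with its neopentyl C9–C11–aryl link, together with fixing C4 beside quaternary C5. The plan exploits the fact that C8, C9 (with their cis methyls) and C11 are the β-carbon, α-carbon and formyl carbon of (E)-2-methylbut-2-enal, while C7 and C10 are the termini of a ring-A vinylcyclohexene, so one cycloaddition builds ring B and sets C8, C9 and C10. The C5=C6 olefin that this cycloaddition leaves lies β,γ to a masked C3 carbonyl, which is the handle needed afterwards for C5 and C4.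

## Logic of the disconnections

25 to 23: the aryl O–CH2OCH3 bond is cut. The phenol has to be masked through organolithium, radical, cuprate and titanium chemistry, and the acetal chosen can be removed at the end without protic acid. The forward step must leave the isopropylidene and the acid untouched.

23 to 21: the two C–O bonds of the carboxyl group are cut, so the acid carbon is carried as the silicon-bearing carbon of an alkynylsilane. This lets the three-carbon chain enter as a reactive propargylic electrophile and keeps an ester out of the titanium step. The forward hydroboration must ignore the tetrasubstituted olefin.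

21 to 20: the C3=C(CH3)2 double bond is cut to a C3 ketone and acetone. Keeping oxygen at C3 until this point lets it activate C4 and C5 first. The forward olefination must be non-basic, because C4 is still α to the carbonyl.

20 to 17 and 18: the C4–CH2 bond is cut. Compound 17 holds the C3–C4 enolate in regiodefined form, so no choice between C2 and C4 arises. The forward alkylation must occur on the face that carries the C5 methyl and H10.

17 to 16: the C5–CH3 bond is cut. This removes the quaternary centre C5 and returns an enone whose conjugate addition delivers exactly the enolate needed for the previous cut. The methyl must arrive cis to H10.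

16 to 14: a functional-group change only, the enone being traced to the ketal with its β,γ-olefin. The forward hydrolysis and conjugation must not disturb C10, which is γ to the enone.

14 to 13, then to 7 and 10: the C11–aryl bond and the C11–O bond are cut. C11 is neopentyl, so a displacement is ruled out and the bond is made by carbonyl addition followed by deoxygenation. The aldehyde of 7 is the natural acceptor and cannot enolise.

10 to 9 to 8: the aryl C–Br and O–CH2 bonds are cut. Bromination ortho to the free hydroxyl fixes the site of the later lithium, and the acetal then also stabilises the aryllithium.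

7 to 5 and 6: the C7–C8 and C9–C10 bonds are cut, opening ring B. This removes three stereocentres and one quaternary carbon at once and leaves two achiral partners. The forward cycloaddition must be regio-, endo- and face-selective. The dioxolane in 5 is kept because it masks C3, keeps the ring olefin out of conjugation, and later gives the enone on hydrolysis.

5 to 3 and 4, then to 1: the vinyl–ring bond and the enol O–S bond are cut. The forward enolisation must occur on the side of the ketone away from the ketal.

## Other disconnections considered

Alternative 1: The cut is the C4–C5 bond of ring A in the octalinone A1, paired with the C2–C7 bond of a bicyclo[2.2.2]octenol A2 that is broken. In the forward key step the potassium alkoxide of A2 (KH, 18-crown-6) undergoes an anionic oxy-Cope shift to the enolate of A1. In its favour, one stereospecific pericyclic step fixes C4 and C5 relative to C8–C10, makes the quaternary C5 and guarantees the cis fusion. C4 in A1 is not α to a carbonyl and cannot epimerise; on control of C4 and C5 this alternative is better than the chosen plan. Against it, the cage enforces a boat-like array, so only a (Z)-alkenyl group in A2 places the chain cis to the C5 methyl. That puts the chain in the crowded inside position and requires a face-selective (Z)-alkenylmetal addition. The carbonyl of A1 also emerges at C2, so a 1,2-transposition to C3 is needed before the isopropylidene can be made, and the C6=C7 olefin and the protected primary alcohol need further steps. A2 itself needs a dearomatisation–cycloaddition that must set C8 and C9 with a poorly reactive trisubstituted alkene, and its absolute configuration must come from an auxiliary or a resolution. On mechanism the two key steps are equally well founded; on structure the chosen plan starts from far simpler partners; on step economy the alternative is clearly longer.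

Alternative 2: The cut is the C5–C10 and C8–C9 bonds of the octalin aldehyde A3, so both rings come from the acyclic trienal A4. The forward key step is a Me2AlCl-promoted intramolecular Diels–Alder reaction of the (Z)-2-methylenal onto the (Z,E)-diene. In its favour, both rings and four stereocentres arise together from olefin geometry, the cis fusion follows from the Z-diene, and the C3 oxygen and the C4 chain are already in place. No enolate alkylation at C4 and no conjugate addition at C5 are needed afterwards, which is better than the chosen plan. Against it, a trisubstituted Z-diene with an inside substituent reaches the s-cis form reluctantly and can divert by 1,5-hydrogen shift. Lewis-acid isomerisation of the (Z)-enal would invert C9. Facial selectivity rests on the allylic C3/C4 centres and is plausible but not assured. A4 needs three defined olefin geometries and two stereocentres, a long linear sequence. A3 still requires the same aryl addition and deoxygenation, hydrogenation of C6=C7 and the same isopropylidene problem, so the end game is equal to that of the chosen plan. Overall it is longer, because the effort is moved into the precursor.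

Alternative 3: The cut is three C–C bonds of the arene in the methyl ester A5. The forward key step is a Dötz benzannulation of the C9-propargyl decalin A6 with the (E)-propenyl(methoxy)carbene complex A7 and one CO ligand. In its favour, the substitution pattern of the arene follows from the mechanism (the large alkyne substituent ends next to the new hydroxyl, the methoxy para to it). The phenol arrives free, which is better than the chosen plan in protecting-group economy, and the two routes are equal in arene regiocontrol. Against it, the whole decalin problem (five stereocentres and the isopropylidene) is left unsolved and would still need a ring-B construction such as the chosen one. A propargyl group on quaternary C9 cannot be reached from a C9 aldehyde by displacement and would cost several homologation steps. The method uses stoichiometric chromium, and the electron-rich phenol is exposed to oxidation during demetalation. It is therefore not a replacement for the chosen key step but a longer way of attaching the arene.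

Key step: step 3

## Route

Step 1
Reactants: 1 1,4-dioxaspiro[4.5]decan-7-one
Product: 3 1,4-dioxaspiro[4.5]dec-7-en-7-yl trifluoromethanesulfonate, via lithium enolate 2 (not isolated)
Conditions: LiN(iPr)2, THF, −78 °C; PhNTf2, −78 → 0 °C
Reagents that add atoms: N-phenylbis(trifluoromethanesulfonimide), O=S(=O)(N(c1ccccc1)S(=O)(=O)C(F)(F)F)C(F)(F)F
Why: Kinetic deprotonation by the hindered amide should take a C8 proton, remote from the dioxolane, because the C6 protons are neopentyl-like and their removal would set up β-elimination of a ketal oxygen; O-sulfonylation of the enolate then gives the enol triflate (kinetic enol triflate formation).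

Step 2
Reactants: 3 1,4-dioxaspiro[4.5]dec-7-en-7-yl trifluoromethanesulfonate; 4 potassium ethenyltrifluoroborate
Product: 5 7-ethenyl-1,4-dioxaspiro[4.5]dec-7-ene
Conditions: PdCl2(dppf) (cat.), Cs2CO3, THF–H2O, 65 °C
Reagents that add atoms: none
Why: Suzuki–Miyaura coupling: oxidative addition of the alkenyl triflate to zerovalent palladium, transmetalation from the hydrolysed trifluoroborate and reductive elimination; the basic aqueous medium leaves the ketal intact and no stereocentre is involved.

Step 3
Reactants: 5 7-ethenyl-1,4-dioxaspiro[4.5]dec-7-ene; 6 (E)-2-methylbut-2-enal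
Product: 7 (8R,9S,10R)-9-formyl-8,9-dimethyl-Δ5(6)-octalin-3-one ethylene ketal (C8 methyl, C9 methyl and H10 on one face, formyl on the other)
Conditions: (S)-1-(2-methylphenyl)-3,3-diphenyltetrahydro-1H,3H-pyrrolo[1,2-c][1,3,2]oxazaborole (20 mol%), Tf2NH (18 mol%), CH2Cl2, −78 → −20 °C, 5 in excess
Reagents that add atoms: none
Why: Tf2NH protonates the oxazaborolidine nitrogen to give a cationic boron Lewis acid that binds the formyl oxygen of s-trans 6, the formyl C–H being held by the ring oxygen and the C8=C9 bond lying over one phenyl group. Diene 5 then adds in a concerted, asynchronous [4+2] cycloaddition in which C7–C8 bonding runs ahead of C9–C10 bonding; the closest known reaction type is the oxazaborolidinium-catalysed Diels–Alder reaction of 2-substituted enals with 1-vinylcyclohexenes. Ring B closes as a six-membered ring by intermolecular cycloaddition, both ring bonds forming in the one step and the new olefin appearing at C5=C6. Regiochemistry should follow from the diene polarisation: the unsubstituted terminus C7 carries the larger HOMO coefficient and bonds to the β-carbon C8, so the ring terminus C10 bonds to the α-carbon C9. The cis relation of the C8 and C9 methyls is fixed by suprafacial addition to the (E)-olefin. C10 is set relative to C9 by the endo position of the coordinated formyl group, which places C11 cis to C1 and the C9 methyl cis to H10. The absolute sense comes from the catalyst: the stacked phenyl group covers one face of the enal and leaves the Re face of its α-carbon open, which corresponds to 8R,9S,10R. The step needs regio-, endo- and facial selectivity at once; low temperature, excess diene and the non-coordinating triflimide counter-ion are chosen so that the dioxolane is not ionised.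

Step 4
Reactants: 8 4-methoxy-2-methylphenol
Product: 9 2-bromo-4-methoxy-6-methylphenol
Conditions: N-bromosuccinimide, CH2Cl2, −20 → 0 °C
Reagents that add atoms: N-bromosuccinimide, O=C1CCC(=O)N1Br
Why: Electrophilic aromatic bromination; the free hydroxyl is the strongest director, its para position is blocked by methoxy and one ortho position by methyl, so the remaining ortho carbon should be brominated.

Step 5
Reactants: 9 2-bromo-4-methoxy-6-methylphenol
Product: 10 1-bromo-5-methoxy-2-(methoxymethoxy)-3-methylbenzene
Conditions: NaH, MOMCl, THF–DMF, 0 → 25 °C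
Reagents that add atoms: chloromethyl methyl ether, COCCl
Why: O-alkylation of the sodium phenoxide (Williamson-type); the methoxymethyl ether stabilises the later ortho-lithio species by chelation, tolerates base, radicals, cuprates and low-valent titanium, and can be removed at the end without protic acid.

Step 6
Reactants: 10 1-bromo-5-methoxy-2-(methoxymethoxy)-3-methylbenzene; 7 (8R,9S,10R)-9-formyl-8,9-dimethyl-Δ5(6)-octalin-3-one ethylene ketal
Product: 13 O-[(Ar)((8R,9S,10R)-3,3-ethylenedioxy-8,9-dimethyl-Δ5(6)-octalin-9-yl)methyl] S-methyl carbonodithioate (both C11 epimers), via aryllithium 11 (not isolated), via lithium alkoxide 12 (not isolated)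
Conditions: n-BuLi, THF, −78 °C; add 7, −78 → −40 °C; CS2, → 25 °C; MeI
Reagents that add atoms: carbon disulfide, S=C=S; iodomethane, CI
Why: Bromine–lithium exchange gives a chelated aryllithium that adds to the non-enolisable neopentyl aldehyde, and the alkoxide is captured in the same flask as the xanthate; the configuration at C11 is irrelevant because the oxygen is removed in the next step.

Step 7
Reactants: 13 O-[(Ar)((8R,9S,10R)-3,3-ethylenedioxy-8,9-dimethyl-Δ5(6)-octalin-9-yl)methyl] S-methyl carbonodithioate
Product: 14 (8R,9S,10R)-9-(ArCH2)-8,9-dimethyl-Δ5(6)-octalin-3-one ethylene ketal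
Conditions: Bu3SnH, AIBN (cat.), toluene, 110 °C
Reagents that add atoms: none
Why: Barton–McCombie deoxygenation: the stannyl radical adds to the thiocarbonyl, β-scission releases a benzylic radical at C11 and this abstracts hydrogen from the stannane; C9 has no hydrogen, so thermal xanthate elimination is impossible, and the ketal, acetal and trisubstituted olefin are inert.

Step 8
Reactants: 14 (8R,9S,10R)-9-(ArCH2)-8,9-dimethyl-Δ5(6)-octalin-3-one ethylene ketal
Product: 16 (8R,9S,10R)-9-(ArCH2)-8,9-dimethyl-Δ4(5)-octalin-3-one, via β,γ-enone 15 (not isolated)
Conditions: 1 M HCl, THF, 25 °C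
Reagents that add atoms: water, O
Why: Acid hydrolysis of the dioxolane gives the β,γ-enone, which tautomerises through the C3 dienol to the conjugated enone as the thermodynamic product; the aryl acetal hydrolyses far more slowly at this acidity, and mild, short treatment is chosen because C10 is γ to the enone and could epimerise through the extended dienol.

Step 9
Reactants: 16 (8R,9S,10R)-9-(ArCH2)-8,9-dimethyl-Δ4(5)-octalin-3-one
Product: 17 (5R,8R,9S,10S)-9-(ArCH2)-5,8,9-trimethyl-3-(trimethylsilyloxy)-Δ3(4)-octalin (cis-fused, C5 methyl on the face of H10)
Conditions: Me2CuLi (from CuI and MeLi), TMSCl, THF, −78 → −30 °C; Et3N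
Reagents that add atoms: lithium dimethylcuprate, [Li+].C[Cu-]C; chlorotrimethylsilane, C[Si](C)(C)Cl
Why: Silyl-chloride-accelerated cuprate conjugate addition to a β,β-disubstituted enone; the methyl should arrive at C5 on the face of H10, the usual cis-fused outcome for octalones with a fusion hydrogen, reinforced here by the C9 arylmethyl group on the opposite face of ring B. The enolate is captured regiospecifically as the silyl enol ether.

Step 10
Reactants: 17 (5R,8R,9S,10S)-9-(ArCH2)-5,8,9-trimethyl-3-(trimethylsilyloxy)-Δ3(4)-octalin; 18 3-bromo-1-(trimethylsilyl)prop-1-yne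
Product: 20 (4S,5R,8R,9S,10S)-9-(ArCH2)-5,8,9-trimethyl-4-[3-(trimethylsilyl)prop-2-yn-1-yl]decalin-3-one (cis-fused), via lithium enolate 19 (not isolated)
Conditions: MeLi, THF, 0 → 25 °C; then 18, DMPU, −78 → −20 °C
Reagents that add atoms: none
Why: Methyllithium cleaves the O–Si bond to the regiodefined lithium enolate without equilibration, and SN2 alkylation by the propargylic bromide follows (regiospecific enolate alkylation). Attack is expected on the convex face of the cis-fused bicycle, the face of the C5 methyl and H10, because ring B covers the other face; this gives 4S.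

Step 11
Reactants: 20 (4S,5R,8R,9S,10S)-9-(ArCH2)-5,8,9-trimethyl-4-[3-(trimethylsilyl)prop-2-yn-1-yl]decalin-3-one
Product: 21 (4S,5R,8R,9S,10S)-9-(ArCH2)-5,8,9-trimethyl-3-(propan-2-ylidene)-4-[3-(trimethylsilyl)prop-2-yn-1-yl]decalin
Conditions: TiCl3(DME)1.5, Zn–Cu couple, DME, reflux; 20 and acetone (excess) added slowly
Reagents that add atoms: acetone, CC(C)=O
Why: McMurry cross-coupling: low-valent titanium couples the two carbonyl groups reductively and deoxygenates the titanium-bound diolate to the tetrasubstituted olefin; a large excess of volatile acetone should favour the mixed product. The medium is not basic, so C4 should keep its configuration, and after this step C4 no longer adjoins a carbonyl.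

Step 12
Reactants: 21 (4S,5R,8R,9S,10S)-9-(ArCH2)-5,8,9-trimethyl-3-(propan-2-ylidene)-4-[3-(trimethylsilyl)prop-2-yn-1-yl]decalin
Product: 23 3-[(4S,5R,8R,9S,10S)-9-(ArCH2)-5,8,9-trimethyl-3-(propan-2-ylidene)decalin-4-yl]propanoic acid, via alkenylborane 22 (not isolated)
Conditions: (C6H11)2BH (from BH3·SMe2 and cyclohexene), THF, 0 → 25 °C; NaOH, H2O2, 50 °C; citric acid
Reagents that add atoms: hydrogen peroxide, OO; sodium hydroxide, [Na+].[OH-]
Why: Hydroboration of a 1-silylalkyne by a dialkylborane places boron on the silicon-bearing carbon, and alkaline peroxide then turns that carbon into the carboxyl carbon (known hydroboration–oxidation of 1-silylalkynes to carboxylic acids); the hindered tetrasubstituted olefin should not react with the bulky borane.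

Step 13
Reactants: 23 3-[(4S,5R,8R,9S,10S)-9-(ArCH2)-5,8,9-trimethyl-3-(propan-2-ylidene)decalin-4-yl]propanoic acid
Product: 25 3-[(4S,5R,8R,9S,10S)-9-[(2-hydroxy-5-methoxy-3-methylphenyl)methyl]-5,8,9-trimethyl-3-(propan-2-ylidene)decalin-4-yl]propanoic acid (CNP0299684.4), via bis(trimethylsilyl) derivative 24 (not isolated)
Conditions: TMSOTf, 2,2′-bipyridyl, CH2Cl2, 0 → 25 °C; then H2O–THF
Reagents that add atoms: none
Why: The silyl triflate–bipyridyl pair converts an aryl methoxymethyl ether into the aryl silyl ether under buffered conditions, the amine taking up the methoxymethyl cation, and water then frees the phenol and the silylated acid; protic acid, which could move the isopropylidene or lactonise onto it, is avoided.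

## Compound list

1 | 1,4-dioxaspiro[4.5]decan-7-one | O=C1CCCC2(C1)OCCO2 | starting material
2 | lithium 1,4-dioxaspiro[4.5]dec-7-en-7-olate | [Li]OC1=CCCC2(OCCO2)C1 | intermediate (not isolated)
3 | 1,4-dioxaspiro[4.5]dec-7-en-7-yl trifluoromethanesulfonate | O=S(=O)(OC1=CCCC2(OCCO2)C1)C(F)(F)F | intermediate
4 | potassium ethenyltrifluoroborate | C=C[B-](F)(F)F.[K+] | starting material
5 | 7-ethenyl-1,4-dioxaspiro[4.5]dec-7-ene | C=CC1=CCCC2(OCCO2)C1 | intermediate
6 | (E)-2-methylbut-2-enal | C/C=C(\C)C=O | starting material
7 | (8R,9S,10R)-9-formyl-8,9-dimethyl-Δ5(6)-octalin-3-one ethylene ketal | O=C[C@]2(C)[C@@H]3CCC4(OCCO4)CC3=CC[C@H]2C | intermediate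
8 | 4-methoxy-2-methylphenol | COc1ccc(O)c(C)c1 | starting material
9 | 2-bromo-4-methoxy-6-methylphenol | COc1cc(C)c(O)c(Br)c1 | intermediate
10 | 1-bromo-5-methoxy-2-(methoxymethoxy)-3-methylbenzene | COCOc1c(C)cc(OC)cc1Br | intermediate
11 | [5-methoxy-2-(methoxymethoxy)-3-methylphenyl]lithium | [Li]c1cc(OC)cc(C)c1OCOC | intermediate (not isolated)
12 | lithium (Ar)((8R,9S,10R)-3,3-ethylenedioxy-8,9-dimethyl-Δ5(6)-octalin-9-yl)methanolate, both C11 epimers | [Li]OC(c1cc(OC)cc(C)c1OCOC)[C@]2(C)[C@@H]3CCC4(OCCO4)CC3=CC[C@H]2C | intermediate (not isolated)
13 | O-[(Ar)((8R,9S,10R)-3,3-ethylenedioxy-8,9-dimethyl-Δ5(6)-octalin-9-yl)methyl] S-methyl carbonodithioate, both C11 epimers | CSC(=S)OC(c1cc(OC)cc(C)c1OCOC)[C@]2(C)[C@@H]3CCC4(OCCO4)CC3=CC[C@H]2C | intermediate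
14 | (8R,9S,10R)-9-(ArCH2)-8,9-dimethyl-Δ5(6)-octalin-3-one ethylene ketal | COCOc1c(C)cc(OC)cc1C[C@]2(C)[C@@H]3CCC4(OCCO4)CC3=CC[C@H]2C | intermediate
15 | (8R,9S,10R)-9-(ArCH2)-8,9-dimethyl-Δ5(6)-octalin-3-one | COCOc1c(C)cc(OC)cc1C[C@]2(C)[C@@H]3CCC(=O)CC3=CC[C@H]2C | intermediate (not isolated)
16 | (8R,9S,10R)-9-(ArCH2)-8,9-dimethyl-Δ4(5)-octalin-3-one | COCOc1c(C)cc(OC)cc1C[C@]2(C)[C@@H]3CCC(=O)C=C3CC[C@H]2C | intermediate
17 | (5R,8R,9S,10S)-9-(ArCH2)-5,8,9-trimethyl-3-(trimethylsilyloxy)-Δ3(4)-octalin | COCOc1c(C)cc(OC)cc1C[C@]2(C)[C@@H]3CCC(O[Si](C)(C)C)=C[C@]3(C)CC[C@H]2C | intermediate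
18 | 3-bromo-1-(trimethylsilyl)prop-1-yne | C[Si](C)(C)C#CCBr | starting material
19 | lithium (5R,8R,9S,10S)-9-(ArCH2)-5,8,9-trimethyl-Δ3(4)-octalin-3-olate | COCOc1c(C)cc(OC)cc1C[C@]2(C)[C@@H]3CCC(O[Li])=C[C@]3(C)CC[C@H]2C | intermediate (not isolated)
20 | (4S,5R,8R,9S,10S)-9-(ArCH2)-5,8,9-trimethyl-4-[3-(trimethylsilyl)prop-2-yn-1-yl]decalin-3-one | COCOc1c(C)cc(OC)cc1C[C@]2(C)[C@@H]3CCC(=O)[C@@H](CC#C[Si](C)(C)C)[C@]3(C)CC[C@H]2C | intermediate
21 | (4S,5R,8R,9S,10S)-9-(ArCH2)-5,8,9-trimethyl-3-(propan-2-ylidene)-4-[3-(trimethylsilyl)prop-2-yn-1-yl]decalin | COCOc1c(C)cc(OC)cc1C[C@]2(C)[C@@H]3CCC(=C(C)C)[C@@H](CC#C[Si](C)(C)C)[C@]3(C)CC[C@H]2C | intermediate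
22 | alkenylborane of 21, C4 side chain CH2–CH=C(SiMe3)B(C6H11)2 with the CH2 and silyl groups cis | COCOc1c(C)cc(OC)cc1C[C@]2(C)[C@@H]3CCC(=C(C)C)[C@@H](C/C=C(\[Si](C)(C)C)B(C4CCCCC4)C4CCCCC4)[C@]3(C)CC[C@H]2C | intermediate (not isolated)
23 | 3-[(4S,5R,8R,9S,10S)-9-(ArCH2)-5,8,9-trimethyl-3-(propan-2-ylidene)decalin-4-yl]propanoic acid | COCOc1c(C)cc(OC)cc1C[C@]2(C)[C@@H]3CCC(=C(C)C)[C@@H](CCC(=O)O)[C@]3(C)CC[C@H]2C | intermediate
24 | trimethylsilyl ester of the target with the phenol as its trimethylsilyl ether | COc1cc(C)c(O[Si](C)(C)C)c(C[C@]2(C)[C@@H]3CCC(=C(C)C)[C@@H](CCC(=O)O[Si](C)(C)C)[C@]3(C)CC[C@H]2C)c1 | intermediate (not isolated)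
25 | 3-[(4S,5R,8R,9S,10S)-9-[(2-hydroxy-5-methoxy-3-methylphenyl)methyl]-5,8,9-trimethyl-3-(propan-2-ylidene)decalin-4-yl]propanoic acid | COc1cc(C)c(O)c(C[C@]2(C)[C@@H]3CCC(=C(C)C)[C@@H](CCC(=O)O)[C@]3(C)CC[C@H]2C)c1 | target

## Step count and risk

Total: 13 steps. Longest linear sequence: 11 steps (1 to 25 through steps 1, 2, 3 and 6 to 13); steps 4 and 5 form the two-step aryl branch.

Least certain steps:

Step 3 (key step). The most likely failure is too slow a cycloaddition at the temperatures where the catalyst still discriminates, since a trisubstituted enal meets a diene of only moderate reactivity. Acid-induced loss of the diene (oligomerisation, ketal ionisation) and erosion of endo and facial selectivity would then compete. Fallback: setting out from 5 and 6, the cycloaddition is run with an achiral aluminium Lewis acid (Me2AlCl, CH2Cl2) to the racemic aldehyde F1. Condensation with (1S,2S)-N,N′-dimethyl-1,2-diphenylethane-1,2-diamine gives the diastereomeric aminals F2 (from the 8R,9S,10R aldehyde) and F3 (from its enantiomer). These are separated by chromatography, and mild hydrolysis of F2 on wet silica, much faster than that of the dioxolane, returns to the route at 7.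

Step 11. Reductive coupling at a hindered, α-branched carbonyl may stall at the diol stage or favour homocoupling and simple reduction. Prolonged heating with Lewis-acidic titanium may enolise C4 or attack the alkynylsilane. Fallback: setting out from 20, the lithium enolate of S-phenyl 2-methylpropanethioate is added (THF, −78 → 0 °C); the aldolate closes onto the thioester to give the spiro β-lactone F4. Thermolysis of F4 (toluene, 110 °C) extrudes CO2 and returns to the route at 21.

Step 10. Alkylation may take place on the wrong face of C4, or proton transfer may move the enolate to C2 before alkylation, because the nucleophilic carbon adjoins quaternary C5.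

Step 9. Methyl transfer may occur on the wrong face of C5, giving the trans-fused skeleton, or may be slow at a β,β-disubstituted carbon flanked by C10 and C9. Fallback: setting out from 16, Luche reduction (NaBH4, CeCl3, MeOH) gives the allylic alcohol F5 with the hydroxyl on the face of H10. Hydroxyl-directed Simmons–Smith cyclopropanation (Et2Zn, CH2I2) gives the cyclopropyl carbinol F6 on that same face, and Dess–Martin oxidation gives the cyclopropyl ketone F7. Li/NH3 then cleaves the cyclopropane bond that overlaps the carbonyl, which creates the C5 methyl and the lithium enolate directly. The fallback returns to the route at 19, which is alkylated with 18 after removal of the ammonia.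

Step 1. Deprotonation may compete at C6, between the carbonyl and the ketal, which would give the regioisomeric triflate and ketal elimination. Fallback: setting out from 1, condensation with 2,4,6-tri(propan-2-yl)benzenesulfonohydrazide gives the hydrazone F8. A Shapiro reaction (n-BuLi, two equivalents) directs the second deprotonation to the less hindered methylene; trapping the alkenyllithium with DMF gives the enal F9. Wittig methylenation (Ph3P=CH2) then returns to the route at 5.

## Further compounds

F1 | step 3 | racemic 9-formyl-8,9-dimethyl-Δ5(6)-octalin-3-one ethylene ketal (relative configuration of 7, both enantiomers) | O=C[C@]2(C)[C@@H]3CCC4(OCCO4)CC3=CC[C@H]2C.O=C[C@@]2(C)[C@H]3CCC4(OCCO4)CC3=CC[C@@H]2C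
F2 | step 3 | (4S,5S)-1,3-dimethyl-4,5-diphenylimidazolidin-2-yl aminal of the (8R,9S,10R) aldehyde | CN1[C@@H](c2ccccc2)[C@H](c2ccccc2)N(C)C1[C@]3(C)[C@@H]4CCC5(OCCO5)CC4=CC[C@H]3C
F3 | step 3 | (4S,5S)-1,3-dimethyl-4,5-diphenylimidazolidin-2-yl aminal of the (8S,9R,10S) aldehyde | CN1[C@@H](c2ccccc2)[C@H](c2ccccc2)N(C)C1[C@@]3(C)[C@H]4CCC5(OCCO5)CC4=CC[C@@H]3C
F4 | step 11 | spiro β-lactone of 20 (3,3-dimethyloxetan-2-one spiro-fused at C3, C3 configuration undefined) | COCOc1c(C)cc(OC)cc1C[C@]2(C)[C@@H]3CCC4(OC(=O)C4(C)C)[C@@H](CC#C[Si](C)(C)C)[C@]3(C)CC[C@H]2C
F5 | step 9 | (8R,9S,10R)-9-(ArCH2)-8,9-dimethyl-Δ4(5)-octalin-3-ol, hydroxyl on the face of H10 | COCOc1c(C)cc(OC)cc1C[C@]2(C)[C@@H]3CC[C@@H](O)C=C3CC[C@H]2C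
F6 | step 9 | 4,5-methano derivative of F5, cyclopropane on the face of H10 and the hydroxyl | COCOc1c(C)cc(OC)cc1C[C@]2(C)[C@@H]3CC[C@@H](O)[C@H]4C[C@@]34CC[C@H]2C
F7 | step 9 | 4,5-methano-9-(ArCH2)-8,9-dimethyldecalin-3-one, cyclopropane on the face of H10 | COCOc1c(C)cc(OC)cc1C[C@]2(C)[C@@H]3CCC(=O)[C@H]4C[C@@]34CC[C@H]2C
F8 | step 1 | N′-(1,4-dioxaspiro[4.5]decan-7-ylidene)-2,4,6-tri(propan-2-yl)benzenesulfonohydrazide | CC(C)c1cc(C(C)C)c(S(=O)(=O)NN=C2CCCC3(C2)OCCO3)c(C(C)C)c1
F9 | step 1 | 1,4-dioxaspiro[4.5]dec-7-ene-7-carbaldehyde | O=CC1=CCCC2(OCCO2)C1
A1 | alternative 1 | cis-fused octalin-2-one with C6=C7 olefin, product of the oxy-Cope step | COc1cc(C)c(OCOC)c(C[C@]2(C)[C@@H]3CC(=O)C[C@@H](CCCOCc4ccc(OC)cc4)[C@]3(C)C=C[C@H]2C)c1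
A2 | alternative 1 | bicyclo[2.2.2]oct-5-en-2-ol carrying the (Z)-alkenyl group syn to the ring olefin | COc1cc(C)c(OCOC)c(C[C@]2(C)[C@@H]3C[C@@](O)(/C=C\CCCOCc4ccc(OC)cc4)[C@@H](C=C3C)[C@H]2C)c1
A3 | alternative 2 | cis-fused octalin aldehyde with C6=C7 olefin, product of the intramolecular cycloaddition | O=C[C@]2(C)[C@@H]3CC[C@H](O[Si](C)(C)C(C)(C)C)[C@@H](CCCO[Si](C)(C)C(C)(C)C)[C@]3(C)C=C[C@H]2C
A4 | alternative 2 | acyclic trienal with (Z)-2-methylenal and (Z,E)-diene | O=C/C(C)=C\CC[C@H](O[Si](C)(C)C(C)(C)C)[C@@H](CCCO[Si](C)(C)C(C)(C)C)/C(C)=C\C=C\C
A5 | alternative 3 | methyl ester of the target, product of the benzannulation | COc1cc(C)c(O)c(C[C@]2(C)[C@@H]3CCC(=C(C)C)[C@@H](CCC(=O)OC)[C@]3(C)CC[C@H]2C)c1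
A6 | alternative 3 | C9-propargyl decalin methyl ester | C#CC[C@]2(C)[C@@H]3CCC(=C(C)C)[C@@H](CCC(=O)OC)[C@]3(C)CC[C@H]2C
A7 | alternative 3 | pentacarbonyl[(E)-1-methoxybut-2-en-1-ylidene]chromium | C/C=C/C(OC)=[Cr](=C=O)(=C=O)(=C=O)(=C=O)=C=O
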